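The central 2,3-dihydrobenzofuran (O1, C2, C3, C3a, C7a; the ring carrying the styryl group at C5) is read as a contracted 4-aryl-3,4-dihydrocoumarin. O1 and the diarylmethine C3 sit on neighbouring benzo carbons, so O1–C2–C3 maps onto the lactone O–C(=O)–CH2–C4. In one operation, α-bromination and hydroxide treatment contract the six-membered lactone to the five-membered ether ring, expelling the carbonyl carbon as a C2 carboxyl that is later exchanged for the aryl group. The precursor is a 6-chloro-4-aryldihydrocoumarin whose C4 centre comes from a catalytic asymmetric conjugate arylation. The same sequence builds the eastern dihydrobenzofuran, which, dehydrogenated, also supplies the western benzofuran.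

Key step: step 11

Assumption: the Rh/SEGPHOS arylations of both coumarins are taken to follow the facial sense of the parent system, where the (R)-ligand gives the (4R)-4-arylchroman-2-one (the CIP order C4a > aryl > C3 holds for 6 and 16); if the sense is reversed, the ligand enantiomers are exchanged.

Step 1
Reactants: 1 1-chloro-3,5-dimethoxybenzene
Product: 2 2-chloro-4,6-dimethoxybenzaldehyde
Conditions: POCl3, DMF, 0 °C to 80 °C; aq. NaOAc
Reagents that add atoms: N,N-dimethylformamide CN(C)C=O (formyl carbon); water O (formyl oxygen)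
Why: Vilsmeier–Haack formylation should attack the ring carbon para to one methoxy group and ortho to the other (next to chlorine), the position between the two methoxy groups being the more hindered one.

Step 2
Reactants: 2 2-chloro-4,6-dimethoxybenzaldehyde
Product: 3 2-chloro-6-hydroxy-4-methoxybenzaldehyde
Conditions: BCl3, CH2Cl2, −78 °C to 0 °C; H2O
Reagents that add atoms: none
Why: Chelation-directed Lewis acid ether cleavage: BCl3 bound to the aldehyde oxygen should remove only the ortho methyl ether and leave the para one.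

Step 3
Reactants: 3 2-chloro-6-hydroxy-4-methoxybenzaldehyde
Product: 4 5-chloro-7-methoxy-2H-chromen-2-one
Conditions: Ph3P=CHCO2Et, N,N-diethylaniline, 210 °C
Reagents that add atoms: ethyl (triphenylphosphoranylidene)acetate CCOC(=O)C=P(c1ccccc1)(c1ccccc1)c1ccccc1
Why: Wittig olefination of the salicylaldehyde, thermal E/Z equilibration and lactonization of the Z-cinnamate make up the standard one-pot coumarin synthesis.

Step 4
Reactants: 4 5-chloro-7-methoxy-2H-chromen-2-one; 5 (3,5-dimethoxyphenyl)boronic acid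
Product: 6 (4S)-5-chloro-4-(3,5-dimethoxyphenyl)-7-methoxy-3,4-dihydro-2H-chromen-2-one
Conditions: Rh(acac)(C2H4)2 (3 mol %), (S)-SEGPHOS (3.3 mol %), 5 (5 equiv), 1,4-dioxane/H2O 10:1, 60 °C
Reagents that add atoms: none
Why: Hayashi–Miyaura conjugate addition: the aryl–rhodium species inserts the coumarin C3=C4 bond on the face chosen by the bisphosphine, so C4 (the later C3 of the eastern dihydrobenzofuran) should be set as S by catalyst control, and the aryl chloride is inert to monovalent rhodium.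

Step 5
Reactants: 6 (4S)-5-chloro-4-(3,5-dimethoxyphenyl)-7-methoxy-3,4-dihydro-2H-chromen-2-one
Product: 9 (2S,3S)-4-chloro-3-(3,5-dimethoxyphenyl)-6-methoxy-2,3-dihydro-1-benzofuran-2-carboxylic acid, via trans-3-bromolactone 7 (not isolated), via ring-opened bromo phenolate 8 (not isolated)
Conditions: LiN(SiMe3)2, THF, −78 °C; BrCl2CCCl2Br, −78 °C; then LiOH, H2O, 0 °C to rt; aq. HCl
Reagents that add atoms: 1,2-dibromo-1,1,2,2-tetrachloroethane BrC(Cl)(Cl)C(Cl)(Cl)Br (bromine of 7 and 8 only); lithium hydroxide [Li+].[OH-] (carboxyl oxygen)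
Why: Enolate bromination followed by a Perkin-type ring contraction: hydroxide opens the trans bromolactone 7 and the phenoxide of 8 displaces bromide in a 5-exo-tet Williamson closure (SN2 inversion, trans acid expected), C3 keeping the configuration of C4 of 6, while the C2 configuration is irrelevant because this centre is planarised in step 6.

Step 6
Reactants: 9 (2S,3S)-4-chloro-3-(3,5-dimethoxyphenyl)-6-methoxy-2,3-dihydro-1-benzofuran-2-carboxylic acid; 10 4-iodoanisole
Product: 11 (2S,3S)-4-chloro-3-(3,5-dimethoxyphenyl)-6-methoxy-2-(4-methoxyphenyl)-2,3-dihydro-1-benzofuran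
Conditions: 10 (1.5 equiv), Ir[dF(CF3)ppy]2(dtbbpy)PF6 (1 mol %), NiCl2·glyme (10 mol %), dtbbpy (15 mol %), Cs2CO3, DMF, blue LEDs, rt
Reagents that add atoms: none
Why: Decarboxylative sp3–sp2 cross-coupling under dual photoredox/nickel catalysis: the carboxylate is oxidised to the α-oxy C2 radical, which the arylnickel species should couple on the face anti to the C3 aryl group (2,3-trans, 2S, by substrate control), and the aryl chloride does not react with nickel at room temperature.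

Step 7
Reactants: 11 (2S,3S)-4-chloro-3-(3,5-dimethoxyphenyl)-6-methoxy-2-(4-methoxyphenyl)-2,3-dihydro-1-benzofuran
Product: 12 [(2S,3S)-3-(3,5-dimethoxyphenyl)-6-methoxy-2-(4-methoxyphenyl)-2,3-dihydro-1-benzofuran-4-yl]boronic acid
Conditions: B2(OH)4 (3 equiv), Pd(OAc)2 (2 mol %), XPhos (6 mol %), KOAc, EtOH, 80 °C
Reagents that add atoms: tetrahydroxydiboron OB(O)B(O)O
Why: Miyaura-type borylation: XPhos-ligated zerovalent palladium inserts into the hindered aryl C–Cl bond and tetrahydroxydiboron delivers the boronic acid directly, the stereocentres not being involved.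

Step 8
Reactants: 11 (2S,3S)-4-chloro-3-(3,5-dimethoxyphenyl)-6-methoxy-2-(4-methoxyphenyl)-2,3-dihydro-1-benzofuran
Product: 13 4-chloro-3-(3,5-dimethoxyphenyl)-6-methoxy-2-(4-methoxyphenyl)-1-benzofuran
Conditions: DDQ (1.5 equiv), 1,4-dioxane, 100 °C
Reagents that add atoms: none
Why: Quinone dehydrogenation: DDQ abstracts hydride from C2 (the cation is stabilised by the ring oxygen and the 4-methoxyphenyl group) and loss of the C3 proton aromatises the ring, so the western benzofuran is drawn from the same intermediate and the stereocentres are erased on purpose.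

Step 9
Reactants: 13 4-chloro-3-(3,5-dimethoxyphenyl)-6-methoxy-2-(4-methoxyphenyl)-1-benzofuran
Product: 14 3-(3,5-dimethoxyphenyl)-4-ethenyl-6-methoxy-2-(4-methoxyphenyl)-1-benzofuran
Conditions: CH2=CHBF3K (1.5 equiv), Pd(OAc)2 (3 mol %), SPhos (6 mol %), K2CO3, 1,4-dioxane/H2O 9:1, 90 °C
Reagents that add atoms: potassium vinyltrifluoroborate [K+].C=C[B-](F)(F)F
Why: Suzuki–Miyaura vinylation of the aryl chloride with the air-stable vinyltrifluoroborate, made possible by the electron-rich biarylphosphine.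

Step 10
Reactants: 12 [(2S,3S)-3-(3,5-dimethoxyphenyl)-6-methoxy-2-(4-methoxyphenyl)-2,3-dihydro-1-benzofuran-4-yl]boronic acid; 15 6-chloro-2H-chromen-2-one
Product: 16 (4R)-6-chloro-4-[(2S,3S)-3-(3,5-dimethoxyphenyl)-6-methoxy-2-(4-methoxyphenyl)-2,3-dihydro-1-benzofuran-4-yl]-3,4-dihydro-2H-chromen-2-one
Conditions: 15 (3 equiv), Rh(acac)(C2H4)2 (5 mol %), (R)-SEGPHOS (5.5 mol %), 1,4-dioxane/H2O 10:1, 60 °C
Reagents that add atoms: none
Why: Hayashi–Miyaura conjugate addition as in step 4: the arylrhodium species from 12 adds to C4 of the coumarin under catalyst control, (R)-SEGPHOS giving the 4R lactone, and the excess of cheap coumarin should trap the hindered aryl–rhodium species before protodeboronation.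

Step 11
Reactants: 16 (4R)-6-chloro-4-[(2S,3S)-3-(3,5-dimethoxyphenyl)-6-methoxy-2-(4-methoxyphenyl)-2,3-dihydro-1-benzofuran-4-yl]-3,4-dihydro-2H-chromen-2-one
Product: 19 (2R,3R)-5-chloro-3-[(2S,3S)-3-(3,5-dimethoxyphenyl)-6-methoxy-2-(4-methoxyphenyl)-2,3-dihydro-1-benzofuran-4-yl]-2,3-dihydro-1-benzofuran-2-carboxylic acid, via trans-3-bromolactone 17 (not isolated), via ring-opened bromo phenolate 18 (not isolated)
Conditions: LiN(SiMe3)2 (1.1 equiv), THF, −78 °C; BrCl2CCCl2Br, −78 °C; then LiOH, H2O, 0 °C to rt; aq. HCl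
Reagents that add atoms: 1,2-dibromo-1,1,2,2-tetrachloroethane BrC(Cl)(Cl)C(Cl)(Cl)Br (bromine of 17 and 18 only); lithium hydroxide [Li+].[OH-] (carboxyl oxygen)
Why: LiN(SiMe3)2 enolises the lactone at its only α-CH2 and the enolate is brominated anti to the pseudo-axial C4 aryl group to give the trans bromolactone 17; hydroxide then opens the aryl ester and the released phenoxide displaces bromide at the α-carbon, so the six-membered lactone ring (O1, C2, C3, C4, C4a, C8a) becomes the five-membered ring (O1, C2, C3, C3a, C7a) with the former carbonyl carbon pushed out as the C2 carboxyl group. The closest known reaction type is the Perkin coumarin-to-benzofuran ring contraction (3-halocoumarin to coumarilic acid), run here at the 3,4-dihydro level, where the C–O bond forms by intramolecular Williamson substitution. The ring closes in the 5-exo-tet mode. C3 keeps the configuration installed at C4 of 16 because no bond to it is broken; C2 is set by SN2 inversion of the trans bromide and should come out trans to the C3 aryl group, although its configuration is irrelevant because it becomes a radical centre in step 12. The step needs enolisation at the lactone α-carbon and not at the benzylic C–H bonds, which the large acidity difference at −78 °C secures. It also needs ring opening to outrun dehydrobromination to the coumarin: in the trans bromolactone the C4 hydrogen is syn to bromine, so no anti elimination is available, and hydroxide attack on the activated aryl ester is fast at 0 °C.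

Step 12
Reactants: 19 (2R,3R)-5-chloro-3-[(2S,3S)-3-(3,5-dimethoxyphenyl)-6-methoxy-2-(4-methoxyphenyl)-2,3-dihydro-1-benzofuran-4-yl]-2,3-dihydro-1-benzofuran-2-carboxylic acid; 10 4-iodoanisole
Product: 20 (2R,3R)-5-chloro-2-(4-methoxyphenyl)-3-[(2S,3S)-3-(3,5-dimethoxyphenyl)-6-methoxy-2-(4-methoxyphenyl)-2,3-dihydro-1-benzofuran-4-yl]-2,3-dihydro-1-benzofuran
Conditions: 10 (1.5 equiv), Ir[dF(CF3)ppy]2(dtbbpy)PF6 (1 mol %), NiCl2·glyme (10 mol %), dtbbpy (15 mol %), Cs2CO3, DMF, blue LEDs, rt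
Reagents that add atoms: none
Why: Decarboxylative photoredox/nickel arylation as in step 6: the α-oxy C2 radical of the newly contracted ring should be arylated anti to the very large C3 substituent, setting C2 as R (2,3-trans) by substrate control without opening the ring.

Step 13
Reactants: 20 (2R,3R)-5-chloro-2-(4-methoxyphenyl)-3-[(2S,3S)-3-(3,5-dimethoxyphenyl)-6-methoxy-2-(4-methoxyphenyl)-2,3-dihydro-1-benzofuran-4-yl]-2,3-dihydro-1-benzofuran; 14 3-(3,5-dimethoxyphenyl)-4-ethenyl-6-methoxy-2-(4-methoxyphenyl)-1-benzofuran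
Product: 21 (2R,3R)-5-{(E)-2-[3-(3,5-dimethoxyphenyl)-6-methoxy-2-(4-methoxyphenyl)-1-benzofuran-4-yl]ethenyl}-2-(4-methoxyphenyl)-3-[(2S,3S)-3-(3,5-dimethoxyphenyl)-6-methoxy-2-(4-methoxyphenyl)-2,3-dihydro-1-benzofuran-4-yl]-2,3-dihydro-1-benzofuran (nona-O-methyl ether of the target)
Conditions: 14 (1.2 equiv), Pd2(dba)3 (2.5 mol %), P(t-Bu)3·HBF4 (10 mol %), Cy2NMe, 1,4-dioxane, 110 °C
Reagents that add atoms: none
Why: Mizoroki–Heck reaction: zerovalent palladium with P(t-Bu)3 activates the electron-rich aryl chloride, and syn insertion at the terminal alkene carbon followed by syn β-hydride elimination should give the E-stilbene.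

Step 14
Reactants: 21 nona-O-methyl ether of the target
Product: 22 target CNP0135983.1
Conditions: BBr3 (30 equiv), CH2Cl2, −78 °C to rt; then MeOH/H2O, 0 °C
Reagents that add atoms: none
Why: Lewis acid cleavage of all nine aryl methyl ethers with BBr3; any reversible ionisation of the C2–O bonds of the two dihydrobenzofurans should reclose to the more stable 2,3-trans rings, so the four stereocentres and the E-alkene should be kept.

Compound list
1 | 1-chloro-3,5-dimethoxybenzene | COc1cc(Cl)cc(OC)c1 | starting material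
2 | 2-chloro-4,6-dimethoxybenzaldehyde | COc1cc(Cl)c(C=O)c(OC)c1 | intermediate
3 | 2-chloro-6-hydroxy-4-methoxybenzaldehyde | COc1cc(Cl)c(C=O)c(O)c1 | intermediate
4 | 5-chloro-7-methoxy-2H-chromen-2-one | COc1cc(Cl)c2ccc(=O)oc2c1 | intermediate
5 | (3,5-dimethoxyphenyl)boronic acid | COc1cc(cc(OC)c1)B(O)O | starting material
6 | (4S)-5-chloro-4-(3,5-dimethoxyphenyl)-7-methoxy-3,4-dihydro-2H-chromen-2-one | COc1cc(Cl)c2[C@@H](CC(=O)Oc2c1)c1cc(OC)cc(OC)c1 | intermediate
7 | (3R,4S)-3-bromo-5-chloro-4-(3,5-dimethoxyphenyl)-7-methoxy-3,4-dihydro-2H-chromen-2-one (trans) | COc1cc(Cl)c2[C@@H]([C@@H](Br)C(=O)Oc2c1)c1cc(OC)cc(OC)c1 | intermediate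
8 | (2R,3S)-2-bromo-3-(2-chloro-6-hydroxy-4-methoxyphenyl)-3-(3,5-dimethoxyphenyl)propanoic acid (formed as its dilithium salt) | COc1cc(Cl)c([C@@H]([C@@H](Br)C(=O)O)c2cc(OC)cc(OC)c2)c(O)c1 | intermediate
9 | (2S,3S)-4-chloro-3-(3,5-dimethoxyphenyl)-6-methoxy-2,3-dihydro-1-benzofuran-2-carboxylic acid | COc1cc(Cl)c2[C@@H]([C@H](Oc2c1)C(=O)O)c1cc(OC)cc(OC)c1 | intermediate
10 | 4-iodoanisole | COc1ccc(I)cc1 | starting material
11 | (2S,3S)-4-chloro-3-(3,5-dimethoxyphenyl)-6-methoxy-2-(4-methoxyphenyl)-2,3-dihydro-1-benzofuran | COc1cc(Cl)c2[C@@H]([C@H](Oc2c1)c1ccc(OC)cc1)c1cc(OC)cc(OC)c1 | intermediate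
12 | [(2S,3S)-3-(3,5-dimethoxyphenyl)-6-methoxy-2-(4-methoxyphenyl)-2,3-dihydro-1-benzofuran-4-yl]boronic acid | COc1cc(B(O)O)c2[C@@H]([C@H](Oc2c1)c1ccc(OC)cc1)c1cc(OC)cc(OC)c1 | intermediate
13 | 4-chloro-3-(3,5-dimethoxyphenyl)-6-methoxy-2-(4-methoxyphenyl)-1-benzofuran | COc1cc(Cl)c2c(-c3cc(OC)cc(OC)c3)c(-c3ccc(OC)cc3)oc2c1 | intermediate
14 | 3-(3,5-dimethoxyphenyl)-4-ethenyl-6-methoxy-2-(4-methoxyphenyl)-1-benzofuran | C=Cc1cc(OC)cc2oc(-c3ccc(OC)cc3)c(-c3cc(OC)cc(OC)c3)c12 | intermediate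
15 | 6-chloro-2H-chromen-2-one | Clc1ccc2oc(=O)ccc2c1 | starting material
16 | (4R)-6-chloro-4-[(2S,3S)-3-(3,5-dimethoxyphenyl)-6-methoxy-2-(4-methoxyphenyl)-2,3-dihydro-1-benzofuran-4-yl]-3,4-dihydro-2H-chromen-2-one | COc1cc([C@H]3CC(=O)Oc4ccc(Cl)cc43)c2[C@@H]([C@H](Oc2c1)c1ccc(OC)cc1)c1cc(OC)cc(OC)c1 | intermediate
17 | (3S,4R)-3-bromo-6-chloro-4-[(2S,3S)-3-(3,5-dimethoxyphenyl)-6-methoxy-2-(4-methoxyphenyl)-2,3-dihydro-1-benzofuran-4-yl]-3,4-dihydro-2H-chromen-2-one (trans) | COc1cc([C@H]3[C@H](Br)C(=O)Oc4ccc(Cl)cc43)c2[C@@H]([C@H](Oc2c1)c1ccc(OC)cc1)c1cc(OC)cc(OC)c1 | intermediate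
18 | (2S,3R)-2-bromo-3-(5-chloro-2-hydroxyphenyl)-3-[(2S,3S)-3-(3,5-dimethoxyphenyl)-6-methoxy-2-(4-methoxyphenyl)-2,3-dihydro-1-benzofuran-4-yl]propanoic acid (formed as its dilithium salt) | COc1cc([C@@H]([C@H](Br)C(=O)O)c3cc(Cl)ccc3O)c2[C@@H]([C@H](Oc2c1)c1ccc(OC)cc1)c1cc(OC)cc(OC)c1 | intermediate
19 | (2R,3R)-5-chloro-3-[(2S,3S)-3-(3,5-dimethoxyphenyl)-6-methoxy-2-(4-methoxyphenyl)-2,3-dihydro-1-benzofuran-4-yl]-2,3-dihydro-1-benzofuran-2-carboxylic acid | COc1cc([C@H]3[C@H](C(=O)O)Oc4ccc(Cl)cc43)c2[C@@H]([C@H](Oc2c1)c1ccc(OC)cc1)c1cc(OC)cc(OC)c1 | intermediate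
20 | (2R,3R)-5-chloro-2-(4-methoxyphenyl)-3-[(2S,3S)-3-(3,5-dimethoxyphenyl)-6-methoxy-2-(4-methoxyphenyl)-2,3-dihydro-1-benzofuran-4-yl]-2,3-dihydro-1-benzofuran | COc1cc([C@H]3[C@H](c5ccc(OC)cc5)Oc4ccc(Cl)cc43)c2[C@@H]([C@H](Oc2c1)c1ccc(OC)cc1)c1cc(OC)cc(OC)c1 | intermediate
21 | nona-O-methyl ether of the target (central ring 2R,3R; eastern ring 2S,3S; E-stilbene) | COc1cc([C@H]3[C@H](c5ccc(OC)cc5)Oc4ccc(/C=C/c6cc(OC)cc7oc(-c8ccc(OC)cc8)c(-c8cc(OC)cc(OC)c8)c67)cc43)c2[C@@H]([C@H](Oc2c1)c1ccc(OC)cc1)c1cc(OC)cc(OC)c1 | intermediate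
22 | CNP0135983.1 (nonaphenol; central ring 2R,3R; eastern ring 2S,3S; E-stilbene) | Oc1ccc(-c2oc3cc(O)cc(/C=C/c4ccc5c(c4)[C@@H](c4cc(O)cc6c4[C@H](c4cc(O)cc(O)c4)[C@@H](c4ccc(O)cc4)O6)[C@H](c4ccc(O)cc4)O5)c3c2-c2cc(O)cc(O)c2)cc1 | target

Total step count: 14. Longest linear sequence: 12 steps (steps 1 to 7, then 10 to 14); steps 8 and 9 branch off from 11.

Steps most likely to fail

Step 10. The hindered, ortho-substituted boronic acid is the limiting partner, and slow transmetalation or protodeboronation may outrun insertion of the sluggish coumarin. The fallback reverses the polarity and sets out from chloride 11. A Mizoroki–Heck reaction with tert-butyl acrylate (Pd2(dba)3, P(t-Bu)3·HBF4, Cy2NMe, dioxane, 110 °C) should give tert-butyl (E)-3-[(2S,3S)-3-(3,5-dimethoxyphenyl)-6-methoxy-2-(4-methoxyphenyl)-2,3-dihydro-1-benzofuran-4-yl]prop-2-enoate F1. Conjugate addition of an excess of commercial [2-(benzyloxy)-5-chlorophenyl]boronic acid (Rh(acac)(C2H4)2 with the SEGPHOS or chiral diene enantiomer that gives the 3R centre, dioxane/H2O) should give tert-butyl (3R)-3-[2-(benzyloxy)-5-chlorophenyl]-3-[(2S,3S)-3-(3,5-dimethoxyphenyl)-6-methoxy-2-(4-methoxyphenyl)-2,3-dihydro-1-benzofuran-4-yl]propanoate F2. BCl3 with pentamethylbenzene (CH2Cl2, −78 °C) removes the benzyl ether and the tert-butyl ester, and TsOH in toluene at 60 °C closes the lactone, which comes back to the route at 16.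

Step 4. Insertion of the coumarin into the aryl–rhodium bond may be too slow, because the peri chlorine at C5 crowds C4 and the 7-methoxy group lowers the acceptor strength, so that the boronic acid is consumed by protodeboronation. The fallback sets the same centre by asymmetric conjugate reduction and starts from 3. Addition of 3,5-dimethoxyphenylmagnesium bromide (2.5 equiv, THF, 0 °C) should give 3-chloro-2-[(3,5-dimethoxyphenyl)(hydroxy)methyl]-5-methoxyphenol F3. Oxidation with MnO2 (CH2Cl2, rt) should give (2-chloro-6-hydroxy-4-methoxyphenyl)(3,5-dimethoxyphenyl)methanone F4. (Triphenylphosphoranylidene)ketene, Ph3P=C=C=O, in refluxing toluene (O-acylation, then intramolecular Wittig reaction) should give 5-chloro-4-(3,5-dimethoxyphenyl)-7-methoxy-2H-chromen-2-one F5. Copper hydride 1,4-reduction (Cu(OAc)2, the DTBM-SEGPHOS enantiomer that gives 4S, diethoxymethylsilane, t-BuOH, toluene) returns to the route at 6.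

Step 14. During exhaustive demethylation the acid may protonate the stilbene and trigger Friedel–Crafts cyclisation onto the neighbouring resorcinol rings, or leave some of the nine ethers uncleaved. The fallback removes the methyl groups before the stilbene exists and sets out from 20 and 13.
- Central half: BBr3 on 20 should give the pentaphenol (2R,3R)-5-chloro-2-(4-hydroxyphenyl)-3-[(2S,3S)-3-(3,5-dihydroxyphenyl)-6-hydroxy-2-(4-hydroxyphenyl)-2,3-dihydro-1-benzofuran-4-yl]-2,3-dihydro-1-benzofuran F6, and Ac2O/pyridine its pentaacetate F7.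
- Western half: BBr3 on 13 should give 4-chloro-3-(3,5-dihydroxyphenyl)-2-(4-hydroxyphenyl)-1-benzofuran-6-ol F8. Suzuki–Miyaura vinylation as in step 9 should give 3-(3,5-dihydroxyphenyl)-4-ethenyl-2-(4-hydroxyphenyl)-1-benzofuran-6-ol F9, and Ac2O/pyridine its tetraacetate F10.
- Union: a Mizoroki–Heck reaction of F7 with F10 under the conditions of step 13 should give the nonaacetate of the target F11. Mild methanolysis (K2CO3, MeOH, rt, under argon) returns to the route at 22.

Further compounds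
F1 | step 10 | tert-butyl (E)-3-[(2S,3S)-3-(3,5-dimethoxyphenyl)-6-methoxy-2-(4-methoxyphenyl)-2,3-dihydro-1-benzofuran-4-yl]prop-2-enoate | COc1cc(/C=C/C(=O)OC(C)(C)C)c2[C@@H]([C@H](Oc2c1)c1ccc(OC)cc1)c1cc(OC)cc(OC)c1
F2 | step 10 | tert-butyl (3R)-3-[2-(benzyloxy)-5-chlorophenyl]-3-[(2S,3S)-3-(3,5-dimethoxyphenyl)-6-methoxy-2-(4-methoxyphenyl)-2,3-dihydro-1-benzofuran-4-yl]propanoate | COc1cc([C@@H](CC(=O)OC(C)(C)C)c3cc(Cl)ccc3OCc3ccccc3)c2[C@@H]([C@H](Oc2c1)c1ccc(OC)cc1)c1cc(OC)cc(OC)c1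
F3 | step 4 | 3-chloro-2-[(3,5-dimethoxyphenyl)(hydroxy)methyl]-5-methoxyphenol (racemic) | COc1cc(Cl)c(C(O)c2cc(OC)cc(OC)c2)c(O)c1
F4 | step 4 | (2-chloro-6-hydroxy-4-methoxyphenyl)(3,5-dimethoxyphenyl)methanone | COc1cc(Cl)c(C(=O)c2cc(OC)cc(OC)c2)c(O)c1
F5 | step 4 | 5-chloro-4-(3,5-dimethoxyphenyl)-7-methoxy-2H-chromen-2-one | COc1cc(Cl)c2c(-c3cc(OC)cc(OC)c3)cc(=O)oc2c1
F6 | step 14 | (2R,3R)-5-chloro-2-(4-hydroxyphenyl)-3-[(2S,3S)-3-(3,5-dihydroxyphenyl)-6-hydroxy-2-(4-hydroxyphenyl)-2,3-dihydro-1-benzofuran-4-yl]-2,3-dihydro-1-benzofuran | Oc1cc([C@H]3[C@H](c5ccc(O)cc5)Oc4ccc(Cl)cc43)c2[C@@H]([C@H](Oc2c1)c1ccc(O)cc1)c1cc(O)cc(O)c1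
F7 | step 14 | pentaacetate of F6 | CC(=O)Oc1cc([C@H]3[C@H](c5ccc(OC(C)=O)cc5)Oc4ccc(Cl)cc43)c2[C@@H]([C@H](Oc2c1)c1ccc(OC(C)=O)cc1)c1cc(OC(C)=O)cc(OC(C)=O)c1
F8 | step 14 | 4-chloro-3-(3,5-dihydroxyphenyl)-2-(4-hydroxyphenyl)-1-benzofuran-6-ol | Oc1cc(Cl)c2c(-c3cc(O)cc(O)c3)c(-c3ccc(O)cc3)oc2c1
F9 | step 14 | 3-(3,5-dihydroxyphenyl)-4-ethenyl-2-(4-hydroxyphenyl)-1-benzofuran-6-ol | C=Cc1cc(O)cc2oc(-c3ccc(O)cc3)c(-c3cc(O)cc(O)c3)c12
F10 | step 14 | tetraacetate of F9 | C=Cc1cc(OC(C)=O)cc2oc(-c3ccc(OC(C)=O)cc3)c(-c3cc(OC(C)=O)cc(OC(C)=O)c3)c12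
F11 | step 14 | nonaacetate of the target | CC(=O)Oc1cc([C@H]3[C@H](c5ccc(OC(C)=O)cc5)Oc4ccc(/C=C/c6cc(OC(C)=O)cc7oc(-c8ccc(OC(C)=O)cc8)c(-c8cc(OC(C)=O)cc(OC(C)=O)c8)c67)cc43)c2[C@@H]([C@H](Oc2c1)c1ccc(OC(C)=O)cc1)c1cc(OC(C)=O)cc(OC(C)=O)c1
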